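**Assumption:** the target has no stereocentre, so there is no enantiomer to control; olivetolic acid (CAS 491-72-5) is bought as such.

## Retrosynthetic overview

1. Target ⇒ its benzyl ester (neutral hydrogenolysis last) ⇒ depside aryl-ester bond: 2-hydroxy-4-methoxy-6-(2-oxoheptyl)benzoic acid + benzyl olivetolate.
2. The keto acid ⇒ its enol lactone, 8-hydroxy-6-methoxy-3-pentylisocoumarin (lactone hydrolysis).
3. Key C–C disconnection: aryl C6–CH2 of the 2-oxoheptyl chain. A nucleophilic aryl–Rh carbon (carboxylate-directed C–H activation of 4-methoxysalicylic acid) is joined to the α-carbon of heptan-2-one used as an electrophilic α-oxo-carbene (enolonium equivalent, from a hexanoyl sulfoxonium ylide); both carbons are natively nucleophilic.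
4. Rings: both benzene rings are bought. The only ring formed is the pyranone of the isocoumarin, which closes in the key step and is reopened in the next step.

## Route

Step 1
Reactants: 1 hexanoyl chloride; 2 trimethylsulfoxonium iodide
Product: 4 1-(dimethyl(oxo)-λ6-sulfanylidene)heptan-2-one, via dimethylsulfoxonium methylide 3 (not isolated)
Conditions: 2 (3 equiv), KOtBu (3 equiv), THF, reflux, 2 h; then 1 (1 equiv), 0 °C → rt, 1 h
Reagents that add atoms: none
Why: Corey–Chaykovsky ylide acylation: methylide 3 is C-acylated by the acid chloride and a second equivalent of 3 removes the now acidic α-proton, giving the stabilised β-keto sulfoxonium ylide; no stereocentre.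

Step 2
Reactants: 4 1-(dimethyl(oxo)-λ6-sulfanylidene)heptan-2-one; 5 2-hydroxy-4-methoxybenzoic acid
Product: 7 8-hydroxy-6-methoxy-3-pentyl-1H-isochromen-1-one, via 2-hydroxy-4-methoxy-6-(2-oxoheptyl)benzoic acid 6 (not isolated)
Conditions: 5 (1 equiv), 4 (1.5 equiv), [Cp*RhCl2]2 (4 mol %), AgSbF6 (16 mol %), NaOAc (0.5 equiv), HFIP, 60 → 80 °C, 16 h
Reagents that add atoms: none
Why: Rh(III)-catalysed carboxylate-directed C–H acylmethylation/annulation with a sulfoxonium ylide: concerted metalation–deprotonation at C6 (the only free position ortho to CO2H) gives a nucleophilic aryl–Rh carbon, the ylide binds and loses DMSO to an electrophilic Rh α-oxo-carbene (enolonium equivalent of heptan-2-one) onto which the aryl migrates, and protodemetalation gives 6, which cyclodehydrates to enol lactone 7 under the acidic conditions; no stereocentre is created.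

Step 3
Reactants: 7 8-hydroxy-6-methoxy-3-pentyl-1H-isochromen-1-one
Product: 6 2-hydroxy-4-methoxy-6-(2-oxoheptyl)benzoic acid
Conditions: 5 % aq. KOH, THF, 50 °C, 2 h; then 1 M HCl to pH 2 at 0 °C, EtOAc extraction, no heating; used at once
Reagents that add atoms: potassium hydroxide, [K+].[OH-]
Why: Saponification of the enol lactone: the carboxylate/phenoxide dianion cannot re-close, and cold acidification releases the side chain as the ketone tautomer, giving the same keto acid that passed through unisolated in step 2.

Step 4
Reactants: 8 olivetolic acid (2,4-dihydroxy-6-pentylbenzoic acid)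
Product: 9 benzyl 2,4-dihydroxy-6-pentylbenzoate
Conditions: BnBr (1.05 equiv), KHCO3 (1.2 equiv), DMF, rt, 16 h
Reagents that add atoms: benzyl bromide, BrCc1ccccc1
Why: SN2 O-alkylation of the carboxylate: bicarbonate deprotonates only the carboxylic acid and leaves both phenols protonated, so only the benzyl ester forms, and room temperature avoids decarboxylation.

Step 5
Reactants: 6 2-hydroxy-4-methoxy-6-(2-oxoheptyl)benzoic acid; 9 benzyl 2,4-dihydroxy-6-pentylbenzoate
Product: 10 benzyl 2-hydroxy-4-{[2-hydroxy-4-methoxy-6-(2-oxoheptyl)benzoyl]oxy}-6-pentylbenzoate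
Conditions: DCC (1.1 equiv), dry toluene, 0 °C → rt, 24 h, no base or DMAP; any 7 formed is recovered and recycled through step 3
Reagents that add atoms: none
Why: Carbodiimide (DCC) esterification: the O-acylisourea of 6 is trapped by the free, more nucleophilic 4-OH of 9 (the 2-OH groups of both partners are held in hydrogen bonds to their ortho carbonyls), and base-free, non-acidic conditions at or below rt limit enol-lactonisation of the side-chain ketone back to 7.

Step 6
Reactants: 10 benzyl 2-hydroxy-4-{[2-hydroxy-4-methoxy-6-(2-oxoheptyl)benzoyl]oxy}-6-pentylbenzoate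
Product: 11 2-hydroxy-4-{[2-hydroxy-4-methoxy-6-(2-oxoheptyl)benzoyl]oxy}-6-pentylbenzoic acid
Conditions: H2 (1 atm), 10 % Pd/C, EtOAc, rt, 1–2 h; filter, evaporate cold, crystallise
Reagents that add atoms: none
Why: Catalytic hydrogenolysis of the benzyl ester under neutral conditions: the non-conjugated ketone, the depside aryl ester and the phenols are untouched, and no acid or base is present to expel olivetolic acid by enol-lactonisation.

## Compound list

1 | hexanoyl chloride | CCCCCC(=O)Cl | starting material
2 | trimethylsulfoxonium iodide | C[S+](C)(C)=O.[I-] | starting material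
3 | dimethylsulfoxonium methylide | C=S(C)(C)=O | intermediate
4 | 1-(dimethyl(oxo)-λ6-sulfanylidene)heptan-2-one | CCCCCC(=O)C=S(C)(C)=O | intermediate
5 | 2-hydroxy-4-methoxybenzoic acid | COc1ccc(C(=O)O)c(O)c1 | starting material
6 | 2-hydroxy-4-methoxy-6-(2-oxoheptyl)benzoic acid | CCCCCC(=O)Cc1cc(OC)cc(O)c1C(=O)O | intermediate
7 | 8-hydroxy-6-methoxy-3-pentyl-1H-isochromen-1-one | CCCCCC1=Cc2cc(OC)cc(O)c2C(=O)O1 | intermediate
8 | olivetolic acid (2,4-dihydroxy-6-pentylbenzoic acid) | CCCCCc1cc(O)cc(O)c1C(=O)O | starting material
9 | benzyl 2,4-dihydroxy-6-pentylbenzoate | CCCCCc1cc(O)cc(O)c1C(=O)OCc1ccccc1 | intermediate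
10 | benzyl 2-hydroxy-4-{[2-hydroxy-4-methoxy-6-(2-oxoheptyl)benzoyl]oxy}-6-pentylbenzoate | CCCCCC(=O)Cc1cc(OC)cc(O)c1C(=O)Oc1cc(O)c(C(=O)OCc2ccccc2)c(CCCCC)c1 | intermediate
11 | 2-hydroxy-4-{[2-hydroxy-4-methoxy-6-(2-oxoheptyl)benzoyl]oxy}-6-pentylbenzoic acid | CCCCCC(=O)Cc1cc(OC)cc(O)c1C(=O)Oc1cc(O)c(C(=O)O)c(CCCCC)c1 | target

## Step count and risks

Total step count: 6. Longest linear sequence: 5 (steps 1, 2, 3, 5, 6).

The three steps most likely to fail, in route order (step 5 is the riskiest):

**Step 2.** The free salicylic OH of 5 may hold Rh as an O,O-chelate. The acid may also protonate the ylide and be O-alkylated, or decarboxylate. The fallback masks the phenol and sets out from 4. Commercial 2,4-dimethoxybenzoic acid F1 is used in place of 5 under the same Rh(III) annulation (C6 is again the only ortho C–H) to give 6,8-dimethoxy-3-pentyl-1H-isochromen-1-one F2. BCl3 (CH2Cl2, −78 → 0 °C) then cleaves only the 8-methoxy group, which is peri to the lactone carbonyl and chelates boron. The fallback comes back to the route at 7.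

**Step 3.** The free keto acid 6 may re-lactonise to 7 or decarboxylate on acidification and concentration, and it cannot be chromatographed safely. The fallback sets out from 7 and releases the acid by hydrogenolysis instead of acidification. The lactone is opened with aqueous KOH as before, the solution is brought to pH about 8 with CO2 (phenol reprotonated, carboxylate kept) and evaporated. The potassium carboxylate is alkylated with BnBr in DMF to benzyl 2-hydroxy-4-methoxy-6-(2-oxoheptyl)benzoate F3, a neutral ester that can be purified on silica. H2, Pd/C in EtOAc then frees the acid under neutral conditions. The fallback comes back to the route at 6.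

**Step 5.** The activated acid of 6 can be captured by its own side-chain ketone to give isocoumarin 7 instead of the depside, and the acid is 2,6-disubstituted and therefore slow to couple. The fallback masks the ketone and sets out from 6. Propane-1,3-dithiol and BF3·OEt2 (CH2Cl2, 0 °C) give 2-hydroxy-4-methoxy-6-[(2-pentyl-1,3-dithian-2-yl)methyl]benzoic acid F4, which can no longer enol-lactonise. DCC coupling with 9 as in step 5 gives benzyl 2-hydroxy-4-({2-hydroxy-4-methoxy-6-[(2-pentyl-1,3-dithian-2-yl)methyl]benzoyl}oxy)-6-pentylbenzoate F5. Alkylative hydrolysis of the dithiane (MeI, CaCO3, MeCN–H2O, 40 °C) unmasks the ketone. The fallback comes back to the route at 10, before the hydrogenolysis, so no sulfur reaches the Pd catalyst.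

## Further compounds

F1 | step 2 | 2,4-dimethoxybenzoic acid | COc1ccc(C(=O)O)c(OC)c1
F2 | step 2 | 6,8-dimethoxy-3-pentyl-1H-isochromen-1-one | CCCCCC1=Cc2cc(OC)cc(OC)c2C(=O)O1
F3 | step 3 | benzyl 2-hydroxy-4-methoxy-6-(2-oxoheptyl)benzoate | CCCCCC(=O)Cc1cc(OC)cc(O)c1C(=O)OCc1ccccc1
F4 | step 5 | 2-hydroxy-4-methoxy-6-[(2-pentyl-1,3-dithian-2-yl)methyl]benzoic acid | CCCCCC1(Cc2cc(OC)cc(O)c2C(=O)O)SCCCS1
F5 | step 5 | benzyl 2-hydroxy-4-({2-hydroxy-4-methoxy-6-[(2-pentyl-1,3-dithian-2-yl)methyl]benzoyl}oxy)-6-pentylbenzoate | CCCCCC1(Cc2cc(OC)cc(O)c2C(=O)Oc2cc(O)c(C(=O)OCc3ccccc3)c(CCCCC)c2)SCCCS1
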